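**Plan**
- Retrosynthesis: the C10 formamide goes back to a C10 ketone (cuts C10–N and C10–CH3). Ring A is then opened by a retro-Diels–Alder cut of C1–C6 and C2–C3 to a (7E)-1,7,9-decatrien-3-one.
- Enabling feature: ring A is a cyclohexene with C4=C5 next to the ring-fusion carbon C6. C6 and C1 are bridged by C7–C8–C9–C10, and C10 bears a heteroatom, so it can be a ketone that activates a C1=C2 dienophile from inside the tether.
- Further cuts: diene (C4–C5, C5=C6), enone (C10–C1), oxane ether bond O–C15, and C7–C8, down to geraniol.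
- Forward order: C7/C11 stereodiad, then the chlorinated oxane (ring C), then the diene and vinyl ketone arms. One cycloaddition closes ring B through C1–C6 together with ring A, followed by C10 amination and formylation.
- Stereochemistry: C11 from Sharpless epoxidation; C7 from invertive epoxide opening; C14 from Shi epoxidation then invertive chlorination; C1 and C6 from the endo cycloaddition under control of C7; C10 from convex-face methyl addition to a sulfinyl ketimine.

Key step: step 15

Remark on numbering: in the text, C1–C15 are kalihinane locants of the target. Decalin C1–C10: C1/C6 ring fusion, C4 the methyl-bearing olefinic carbon, C7 bearing the oxane, C10 bearing nitrogen. Oxane C11–C15: C11 quaternary, C14 chlorinated, C15 gem-dimethyl. Ring A = C1–C6, ring B = C1, C6–C10, ring C = the oxane. Compound names use their own IUPAC locants.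

Step 1
Reactants: 1 geraniol
Product: 2 (2S,3S)-2,3-epoxygeraniol
Conditions: Ti(OiPr)4 (5 mol %), L-(+)-diethyl tartrate (6 mol %), t-BuOOH, 4 Å MS, CH2Cl2, −20 °C
Reagents that add atoms: tert-butyl hydroperoxide, CC(C)(C)OO
Why: Katsuki–Sharpless asymmetric epoxidation of an (E)-allylic alcohol, in which the L-tartrate titanium complex delivers oxygen to one face of the 2,3-alkene only (the remote trisubstituted alkene is not an allylic alcohol and stays), setting C11 as (S) and C7 provisionally.

Step 2
Reactants: 2 (2S,3S)-2,3-epoxygeraniol; 3 2-(2-bromoethyl)-1,3-dioxolane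
Product: 5 (2R,3S)-2-[2-(1,3-dioxolan-2-yl)ethyl]-3,7-dimethyloct-6-ene-1,3-diol, via Grignard reagent 4 (not isolated)
Conditions: 3, Mg, THF, 25 °C; then CuI (10 mol %), 2, THF, −30 to 0 °C
Reagents that add atoms: none
Why: Copper-catalysed Grignard (cuprate) opening of a 2,3-epoxy alcohol, which should attack in SN2 fashion at C7, the only epoxide carbon open to backside attack because C11 is fully substituted, so C7 is set (R) by inversion while the C11–O bond and its configuration are kept and C8–C10 arrive at the aldehyde oxidation level.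

Step 3
Reactants: 5 diol
Product: 6 (4S,5R)-5-[2-(1,3-dioxolan-2-yl)ethyl]-2,2,4-trimethyl-4-(4-methylpent-3-en-1-yl)-1,3-dioxane
Conditions: 2,2-dimethoxypropane, PPTS (cat.), CH2Cl2, 23 °C
Reagents that add atoms: 2,2-dimethoxypropane, COC(C)(C)OC
Why: Acid-catalysed transketalisation to the acetonide of the 1,3-diol masks the tertiary C11 hydroxyl (which would otherwise open the later C14–C15 epoxide in a 5-exo mode) and the primary hydroxyl (which would be chlorinated in step 6), without touching a stereocentre.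

Step 4
Reactants: 6 acetonide
Product: 7 (4S,5R)-4-{2-[(2R)-3,3-dimethyloxiran-2-yl]ethyl}-5-[2-(1,3-dioxolan-2-yl)ethyl]-2,2,4-trimethyl-1,3-dioxane
Conditions: Shi ketone (D-fructose-derived, 0.3 equiv), Oxone, K2CO3, Bu4NHSO4 (cat.), MeCN–CH2(OMe)2–aq. borate buffer, 0 °C
Reagents that add atoms: potassium peroxymonosulfate (Oxone), [K+].[O-]S(=O)(=O)OO
Why: Shi asymmetric epoxidation, in which the chiral dioxirane transfers oxygen through a spiro transition state to one face of the only alkene, a trisubstituted R–CH=CMe2 unit for which the D-fructose-derived ketone is expected to give the (R)-epoxide, setting the C14–O configuration by reagent control.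

Step 5
Reactants: 7 epoxide
Product: 8 (3R)-1-{(4S,5R)-5-[2-(1,3-dioxolan-2-yl)ethyl]-2,2,4-trimethyl-1,3-dioxan-4-yl}-4-methylpent-4-en-3-ol
Conditions: Et2Al(TMP) (pre-formed, 4 equiv; TMP = 2,2,6,6-tetramethylpiperidide), toluene, 0 °C
Reagents that add atoms: none
Why: Yamamoto isomerisation of a trisubstituted epoxide to an allylic alcohol, in which the aluminium amide removes a methyl proton through a cyclic syn-elimination and the C15–O bond breaks, so the C14–O bond and its (R) configuration are retained and the isopropenyl group needed for ring closure appears.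

Step 6
Reactants: 8 allylic alcohol
Product: 9 (4S,5R)-4-[(3S)-3-chloro-4-methylpent-4-en-1-yl]-5-[2-(1,3-dioxolan-2-yl)ethyl]-2,2,4-trimethyl-1,3-dioxane
Conditions: PPh3, hexachloroacetone, CH2Cl2, 0 °C
Reagents that add atoms: hexachloroacetone, ClC(Cl)(Cl)C(=O)C(Cl)(Cl)Cl
Why: Magid chlorination (Appel type) of a secondary allylic alcohol, in which chloride displaces the alkoxyphosphonium group by SN2 under neutral conditions, known to proceed with inversion and little allylic transposition, so C14 becomes (S) with the chlorine of the target.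

Step 7
Reactants: 9 allylic chloride
Product: 10 (2R,3S,6S)-6-chloro-2-[2-(1,3-dioxolan-2-yl)ethyl]-3,7-dimethyloct-7-ene-1,3-diol
Conditions: AcOH–THF–H2O (3:1:1), 23 °C
Reagents that add atoms: none
Why: Mild acid hydrolysis of the strained acetonide (a ketal on a tertiary carbinol oxygen) should be much faster than hydrolysis of the aldehyde-derived dioxolane or solvolysis of the secondary allylic chloride, freeing both hydroxyls without touching a stereocentre.

Step 8
Reactants: 10 chloro diol
Product: 12 (2R)-2-[(2S,5S)-5-chloro-2,6,6-trimethyloxan-2-yl]-4-(1,3-dioxolan-2-yl)butan-1-ol, via trifluoroacetoxymercurio oxane 11 (not isolated)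
Conditions: Hg(O2CCF3)2, MeCN, −20 °C; then NaBH4, 3 M NaOH, 0 °C
Reagents that add atoms: none
Why: Intramolecular alkoxymercuration–demercuration (as in the closure of α-terpineol to 1,8-cineole), in which the C11 hydroxyl adds to the mercurinium ion at the more substituted C15 in a 6-exo Markovnikov mode and the CH2–Hg bond is then reduced to CH3, closing ring C with C11 and C14 untouched and the base applied only after the hydroxyl has become an ether.

Step 9
Reactants: 12 oxane alcohol
Product: 13 (2S)-2-[(2S,5S)-5-chloro-2,6,6-trimethyloxan-2-yl]-4-(1,3-dioxolan-2-yl)butanal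
Conditions: Dess–Martin periodinane, CH2Cl2, 0 °C
Reagents that add atoms: none
Why: Dess–Martin oxidation of the primary alcohol under non-basic conditions should give the aldehyde without epimerisation at C7 or β-elimination of the ring oxygen, and the crude aldehyde is used at once.

Step 10
Reactants: 13 aldehyde
Product: 14 2-{(3R,4E)-3-[(2S,5S)-5-chloro-2,6,6-trimethyloxan-2-yl]-5-iodopent-4-en-1-yl}-1,3-dioxolane
Conditions: CrCl2, CHI3, THF–dioxane, 0 to 23 °C
Reagents that add atoms: iodoform, IC(I)I
Why: Takai olefination, in which the geminal dichromium carbenoid from iodoform adds to the aldehyde and eliminates anti to give the (E)-vinyl iodide under non-basic conditions that leave the α-stereocentre C7, the secondary chloride and the acetal intact.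

Step 11
Reactants: 14 vinyl iodide; 15 4,4,5,5-tetramethyl-2-(prop-1-en-2-yl)-1,3,2-dioxaborolane
Product: 16 2-{(3R,4E)-3-[(2S,5S)-5-chloro-2,6,6-trimethyloxan-2-yl]-6-methylhepta-4,6-dien-1-yl}-1,3-dioxolane
Conditions: Pd(PPh3)4 (5 mol %), K3PO4, THF–H2O, 50 °C
Reagents that add atoms: none
Why: Suzuki–Miyaura coupling of an alkenyl iodide with an alkenylboronate proceeds with retention of the (E) geometry and gives the 2-methyl-1,3-diene (C3=C4–C5=C6), while the secondary alkyl chloride does not undergo oxidative addition.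

Step 12
Reactants: 16 diene acetal
Product: 17 (4R,5E)-4-[(2S,5S)-5-chloro-2,6,6-trimethyloxan-2-yl]-7-methylocta-5,7-dienal
Conditions: PPTS, acetone–H2O (4:1), 50 °C
Reagents that add atoms: water, O
Why: Acid-catalysed hydrolysis of the 1,3-dioxolane under weakly acidic conditions unmasks the C10 aldehyde while the diene, the tertiary ether and the chloride should survive.

Step 13
Reactants: 17 dienal
Product: 18 (6R,7E)-6-[(2S,5S)-5-chloro-2,6,6-trimethyloxan-2-yl]-9-methyldeca-1,7,9-trien-3-ol (both C3 epimers)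
Conditions: vinylmagnesium bromide, THF, −78 °C
Reagents that add atoms: vinylmagnesium bromide, C=C[Mg]Br
Why: Grignard 1,2-addition to the aldehyde installs C1 and C2, and the new carbinol centre needs no control because it is oxidised in the next step.

Step 14
Reactants: 18 trienol
Product: 19 (6R,7E)-6-[(2S,5S)-5-chloro-2,6,6-trimethyloxan-2-yl]-9-methyldeca-1,7,9-trien-3-one
Conditions: Dess–Martin periodinane, CH2Cl2, 0 °C; kept below 0 °C and used at once
Reagents that add atoms: none
Why: Dess–Martin oxidation of the secondary allylic alcohol gives the vinyl ketone, which now carries the activating carbonyl at C10 inside the future tether and is kept cold because trienones of this type cyclise on standing.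

Step 15
Reactants: 19 trienone
Product: 20 (4R,4aS,8aS)-4-[(2S,5S)-5-chloro-2,6,6-trimethyloxan-2-yl]-6-methyl-3,4,4a,7,8,8a-hexahydronaphthalen-1(2H)-one
Conditions: Et2AlCl (0.3 equiv), CH2Cl2, −78 to −30 °C
Reagents that add atoms: none
Why: Et2AlCl binds the ketone oxygen and lowers the enone LUMO, so the s-cis vinyl ketone (C1=C2) adds suprafacially to the s-cis (E)-diene (C3=C4–C5=C6) in a concerted, asynchronous [4+2] cycloaddition in which the peripheral C2–C3 bond leads and the internal C1–C6 bond completes the bicycle. The closest known reaction type is the Lewis-acid-promoted type 1 intramolecular Diels–Alder reaction of 1,7,9-decatrien-3-ones, which gives cis-fused 1-octalones and has served for cis-cadinane skeletons. Ring B (C1, C6, C7, C8, C9, C10) closes through the C1–C6 bond as the six-membered tether ring, and ring A (C1–C6, with C4=C5) forms in the same event from the C1–C6 and C2–C3 bonds. C1 and C6 are set cis because the carbonyl inside the four-atom tether is held endo under the diene and the (E) geometry of C5=C6 is transferred. Both centres are set relative to C7 because the tether folds boat-like with the bulky oxanyl group pseudo-equatorial on the exo side, eclipsing C6–H and not C5, so H6 ends trans to H7. The step needs endo over exo selectivity and one diene face: the first should be secured by internal carbonyl activation at low temperature, the second by the C7 stereocentre flanked by the quaternary C11, and the reaction is quenched cold so that C1 of the cis-ketone does not epimerise.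

Step 16
Reactants: 20 cis-octalone; 21 (R)-2-methylpropane-2-sulfinamide
Product: 22 (R)-N-{(4R,4aR,8aS)-4-[(2S,5S)-5-chloro-2,6,6-trimethyloxan-2-yl]-6-methyl-3,4,4a,7,8,8a-hexahydronaphthalen-1(2H)-ylidene}-2-methylpropane-2-sulfinamide
Conditions: Ti(OEt)4 (2 equiv), THF, 60 °C
Reagents that add atoms: none
Why: Ellman condensation, in which Ti(OEt)4 acts as Lewis acid and water scavenger, converts the hindered ketone into the N-sulfinyl ketimine without a Brønsted base, so the cis ring fusion should be kept.

Step 17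
Reactants: 22 sulfinyl ketimine
Product: 23 (R)-N-{(1R,4R,4aR,8aS)-4-[(2S,5S)-5-chloro-2,6,6-trimethyloxan-2-yl]-1,6-dimethyl-1,2,3,4,4a,7,8,8a-octahydronaphthalen-1-yl}-2-methylpropane-2-sulfinamide
Conditions: AlMe3 (1.1 equiv), toluene, −78 °C; then MeLi, −78 °C
Reagents that add atoms: methyllithium, [Li]C
Why: Trimethylaluminium-mediated addition of methyllithium to an N-tert-butanesulfinyl ketimine (Ellman) should deliver methyl to the convex face of the cis-decalin, anti to C2 of ring A (axial on ring B next to C10), and the (R)-sulfinyl group with nitrogen anti to the branched C1 directs through its six-membered chelate to the same face, so C10 is set (R) with nitrogen cis to C2.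

Step 18
Reactants: 23 sulfinamide
Product: 24 (1R,4R,4aR,8aS)-4-[(2S,5S)-5-chloro-2,6,6-trimethyloxan-2-yl]-1,6-dimethyl-1,2,3,4,4a,7,8,8a-octahydronaphthalen-1-amine
Conditions: HCl (4 M in dioxane), MeOH, 0 to 23 °C; then 1 M NaOH
Reagents that add atoms: none
Why: Acidic methanolysis of the N–S bond is the standard removal of the tert-butanesulfinyl group and should be brief enough to leave the trisubstituted alkene, the tertiary ether and the chloride untouched.

Step 19
Reactants: 24 amine
Product: 25 N-{(1R,4R,4aR,8aS)-4-[(2S,5S)-5-chloro-2,6,6-trimethyloxan-2-yl]-1,6-dimethyl-1,2,3,4,4a,7,8,8a-octahydronaphthalen-1-yl}formamide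
Conditions: acetic formic anhydride (pre-formed), pyridine, CH2Cl2, 0 to 23 °C
Reagents that add atoms: acetic formic anhydride, CC(=O)OC=O
Why: N-Formylation with the mixed anhydride, which reacts at its formyl carbonyl and is small enough to acylate a tert-alkyl primary amine, completes the target without touching a stereocentre.

**Compound list**
1 | geraniol | CC(C)=CCC/C(C)=C/CO | starting material
2 | (2S,3S)-2,3-epoxygeraniol | OC[C@@H]1O[C@@]1(C)CCC=C(C)C | intermediate
3 | 2-(2-bromoethyl)-1,3-dioxolane | BrCCC1OCCO1 | starting material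
4 | [2-(1,3-dioxolan-2-yl)ethyl]magnesium bromide | Br[Mg]CCC1OCCO1 | intermediate
5 | (2R,3S)-2-[2-(1,3-dioxolan-2-yl)ethyl]-3,7-dimethyloct-6-ene-1,3-diol | OC[C@H]([C@](O)(C)CCC=C(C)C)CCC1OCCO1 | intermediate
6 | (4S,5R)-5-[2-(1,3-dioxolan-2-yl)ethyl]-2,2,4-trimethyl-4-(4-methylpent-3-en-1-yl)-1,3-dioxane | CC1(C)OC[C@@H](CCC2OCCO2)[C@](C)(CCC=C(C)C)O1 | intermediate
7 | (4S,5R)-4-{2-[(2R)-3,3-dimethyloxiran-2-yl]ethyl}-5-[2-(1,3-dioxolan-2-yl)ethyl]-2,2,4-trimethyl-1,3-dioxane | CC1(C)OC[C@@H](CCC2OCCO2)[C@](C)(CC[C@@H]3C(C)(C)O3)O1 | intermediate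
8 | (3R)-1-{(4S,5R)-5-[2-(1,3-dioxolan-2-yl)ethyl]-2,2,4-trimethyl-1,3-dioxan-4-yl}-4-methylpent-4-en-3-ol | CC1(C)OC[C@@H](CCC2OCCO2)[C@](C)(CC[C@@H](O)C(C)=C)O1 | intermediate
9 | (4S,5R)-4-[(3S)-3-chloro-4-methylpent-4-en-1-yl]-5-[2-(1,3-dioxolan-2-yl)ethyl]-2,2,4-trimethyl-1,3-dioxane | CC1(C)OC[C@@H](CCC2OCCO2)[C@](C)(CC[C@H](Cl)C(C)=C)O1 | intermediate
10 | (2R,3S,6S)-6-chloro-2-[2-(1,3-dioxolan-2-yl)ethyl]-3,7-dimethyloct-7-ene-1,3-diol | OC[C@H]([C@](O)(C)CC[C@H](Cl)C(C)=C)CCC1OCCO1 | intermediate
11 | oxane 12 carrying CH2–Hg–O2CCF3 in place of one C15 methyl (either configuration at C15) | OC[C@H]([C@]1(C)CC[C@H](Cl)C(C)(C[Hg]OC(=O)C(F)(F)F)O1)CCC1OCCO1 | intermediate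
12 | (2R)-2-[(2S,5S)-5-chloro-2,6,6-trimethyloxan-2-yl]-4-(1,3-dioxolan-2-yl)butan-1-ol | OC[C@H]([C@]1(C)CC[C@H](Cl)C(C)(C)O1)CCC1OCCO1 | intermediate
13 | (2S)-2-[(2S,5S)-5-chloro-2,6,6-trimethyloxan-2-yl]-4-(1,3-dioxolan-2-yl)butanal | O=C[C@H]([C@]1(C)CC[C@H](Cl)C(C)(C)O1)CCC1OCCO1 | intermediate
14 | 2-{(3R,4E)-3-[(2S,5S)-5-chloro-2,6,6-trimethyloxan-2-yl]-5-iodopent-4-en-1-yl}-1,3-dioxolane | I/C=C/[C@H]([C@]1(C)CC[C@H](Cl)C(C)(C)O1)CCC1OCCO1 | intermediate
15 | 4,4,5,5-tetramethyl-2-(prop-1-en-2-yl)-1,3,2-dioxaborolane | CC(=C)B1OC(C)(C)C(C)(C)O1 | starting material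
16 | 2-{(3R,4E)-3-[(2S,5S)-5-chloro-2,6,6-trimethyloxan-2-yl]-6-methylhepta-4,6-dien-1-yl}-1,3-dioxolane | C=C(C)/C=C/[C@H]([C@]1(C)CC[C@H](Cl)C(C)(C)O1)CCC1OCCO1 | intermediate
17 | (4R,5E)-4-[(2S,5S)-5-chloro-2,6,6-trimethyloxan-2-yl]-7-methylocta-5,7-dienal | C=C(C)/C=C/[C@H]([C@]1(C)CC[C@H](Cl)C(C)(C)O1)CCC=O | intermediate
18 | (6R,7E)-6-[(2S,5S)-5-chloro-2,6,6-trimethyloxan-2-yl]-9-methyldeca-1,7,9-trien-3-ol (both C3 epimers) | C=C(C)/C=C/[C@H]([C@]1(C)CC[C@H](Cl)C(C)(C)O1)CCC(O)C=C | intermediate
19 | (6R,7E)-6-[(2S,5S)-5-chloro-2,6,6-trimethyloxan-2-yl]-9-methyldeca-1,7,9-trien-3-one | C=C(C)/C=C/[C@H]([C@]1(C)CC[C@H](Cl)C(C)(C)O1)CCC(=O)C=C | intermediate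
20 | (4R,4aS,8aS)-4-[(2S,5S)-5-chloro-2,6,6-trimethyloxan-2-yl]-6-methyl-3,4,4a,7,8,8a-hexahydronaphthalen-1(2H)-one | CC1=C[C@H]2[C@H]([C@]3(C)CC[C@H](Cl)C(C)(C)O3)CCC(=O)[C@H]2CC1 | intermediate
21 | (R)-2-methylpropane-2-sulfinamide | CC(C)(C)[S@@](=O)N | starting material
22 | (R)-N-{(4R,4aR,8aS)-4-[(2S,5S)-5-chloro-2,6,6-trimethyloxan-2-yl]-6-methyl-3,4,4a,7,8,8a-hexahydronaphthalen-1(2H)-ylidene}-2-methylpropane-2-sulfinamide (imine geometry not fixed) | CC1=C[C@H]2[C@H]([C@]3(C)CC[C@H](Cl)C(C)(C)O3)CCC(=N[S@](=O)C(C)(C)C)[C@H]2CC1 | intermediate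
23 | (R)-N-{(1R,4R,4aR,8aS)-4-[(2S,5S)-5-chloro-2,6,6-trimethyloxan-2-yl]-1,6-dimethyl-1,2,3,4,4a,7,8,8a-octahydronaphthalen-1-yl}-2-methylpropane-2-sulfinamide | CC1=C[C@H]2[C@H]([C@]3(C)CC[C@H](Cl)C(C)(C)O3)CC[C@@](C)(N[S@](=O)C(C)(C)C)[C@H]2CC1 | intermediate
24 | (1R,4R,4aR,8aS)-4-[(2S,5S)-5-chloro-2,6,6-trimethyloxan-2-yl]-1,6-dimethyl-1,2,3,4,4a,7,8,8a-octahydronaphthalen-1-amine | CC1=C[C@H]2[C@H]([C@]3(C)CC[C@H](Cl)C(C)(C)O3)CC[C@@](C)(N)[C@H]2CC1 | intermediate
25 | N-{(1R,4R,4aR,8aS)-4-[(2S,5S)-5-chloro-2,6,6-trimethyloxan-2-yl]-1,6-dimethyl-1,2,3,4,4a,7,8,8a-octahydronaphthalen-1-yl}formamide | CC1=C[C@H]2[C@H]([C@]3(C)CC[C@H](Cl)C(C)(C)O3)CC[C@@](C)(NC=O)[C@H]2CC1 | target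

**Step count and risks**

Total step count: 19. Longest linear sequence: 19 steps, from geraniol 1.

The three steps most likely to fail:

Step 8. Divalent mercury is halophilic and may ionise the allylic C14–Cl bond, or the free C11 hydroxyl may displace that chloride in a 5-exo mode before the inductively deactivated alkene is mercurated; either process ends in an isopropenyl oxolane instead of ring C. The fallback sets out from 10 and replaces the metal electrophile by iodine. Iodoetherification (I2, NaHCO3, MeCN, 0 °C) should close the ring in the same 6-exo Markovnikov sense to give (2R)-2-[(2S,5S)-5-chloro-6-(iodomethyl)-2,6-dimethyloxan-2-yl]-4-(1,3-dioxolan-2-yl)butan-1-ol F1. Radical deiodination (Bu3SnH, AIBN, toluene, 80 °C), which reduces the primary C–I bond far faster than the secondary C–Cl bond, then returns to the route at 12.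

Step 16. Condensation of the hindered ketone is slow, and at the temperature it needs the N-sulfinyl imine can tautomerise to its enamine and epimerise C1 to the trans-fused series; deprotonation next to the imine instead of addition in step 17 is part of the same weakness. The fallback sets out from 20 and builds the C10–N bond by rearrangement instead of by addition to C=N:
- Wittig reaction with Ph3P=CHOMe (from the phosphonium chloride and KHMDS, THF, 0 °C) gives the C10 methoxymethylidene analogue of 20 F2.
- Aqueous acid gives the C10 carbaldehyde F3 (C10 epimers).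
- KOt-Bu and MeI methylate the aldehyde enolate from the convex face to give the C10-methyl C10-carbaldehyde F4.
- Pinnick oxidation (NaClO2, NaH2PO4, 2-methyl-2-butene) gives the C10 carboxylic acid F5.
- Diphenylphosphoryl azide and Et3N give the acyl azide F6, which undergoes Curtius rearrangement with retention at 80 °C in toluene to the C10 isocyanate F7.
- LiBHEt3 at −78 °C reduces the isocyanate to the formamide and returns to the route at 25.

Step 6. The activated secondary allylic alcohol may ionise or be attacked at its methylene terminus, which would give the transposed primary allylic chloride or erode the configuration at C14. The fallback sets out from 7 and avoids an allylic chloride altogether. Deoxydichlorination of the epoxide (Ph3P, N-chlorosuccinimide, CH2Cl2), with inversion at C14, gives (4S,5R)-4-[(3S)-3,4-dichloro-4-methylpentyl]-5-[2-(1,3-dioxolan-2-yl)ethyl]-2,2,4-trimethyl-1,3-dioxane F8. Acetonide hydrolysis as in step 7 gives (2R,3S,6S)-6,7-dichloro-2-[2-(1,3-dioxolan-2-yl)ethyl]-3,7-dimethyloctane-1,3-diol F9. AgOTf with 2,6-di-tert-butylpyridine in CH2Cl2 at −40 °C should then remove the tertiary chloride with assistance of the C14 chlorine, and capture at C15 by the C11 hydroxyl returns to the route at 12.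

Further compounds
F1 | step 8 | (2R)-2-[(2S,5S)-5-chloro-6-(iodomethyl)-2,6-dimethyloxan-2-yl]-4-(1,3-dioxolan-2-yl)butan-1-ol (either configuration at the iodomethyl-bearing carbon) | OC[C@H]([C@]1(C)CC[C@H](Cl)C(C)(CI)O1)CCC1OCCO1
F2 | step 16 | enol ether: 20 with C10=O replaced by C10=CH–OMe (E/Z mixture) | CC1=C[C@H]2[C@H]([C@]3(C)CC[C@H](Cl)C(C)(C)O3)CCC(=COC)[C@H]2CC1
F3 | step 16 | aldehyde: 20 with C10=O replaced by C10(H)–CHO (C10 epimers) | CC1=C[C@H]2[C@H]([C@]3(C)CC[C@H](Cl)C(C)(C)O3)CCC(C=O)[C@H]2CC1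
F4 | step 16 | quaternary aldehyde: 25 with CHO in place of NHCHO at C10 | CC1=C[C@H]2[C@H]([C@]3(C)CC[C@H](Cl)C(C)(C)O3)CC[C@@](C)(C=O)[C@H]2CC1
F5 | step 16 | carboxylic acid: 25 with CO2H in place of NHCHO at C10 | CC1=C[C@H]2[C@H]([C@]3(C)CC[C@H](Cl)C(C)(C)O3)CC[C@@](C)(C(=O)O)[C@H]2CC1
F6 | step 16 | acyl azide: 25 with C(=O)N3 in place of NHCHO at C10 | CC1=C[C@H]2[C@H]([C@]3(C)CC[C@H](Cl)C(C)(C)O3)CC[C@@](C)(C(=O)N=[N+]=[N-])[C@H]2CC1
F7 | step 16 | isocyanate: 25 with N=C=O in place of NHCHO at C10 | CC1=C[C@H]2[C@H]([C@]3(C)CC[C@H](Cl)C(C)(C)O3)CC[C@@](C)(N=C=O)[C@H]2CC1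
F8 | step 6 | (4S,5R)-4-[(3S)-3,4-dichloro-4-methylpentyl]-5-[2-(1,3-dioxolan-2-yl)ethyl]-2,2,4-trimethyl-1,3-dioxane | CC1(C)OC[C@@H](CCC2OCCO2)[C@](C)(CC[C@H](Cl)C(C)(C)Cl)O1
F9 | step 6 | (2R,3S,6S)-6,7-dichloro-2-[2-(1,3-dioxolan-2-yl)ethyl]-3,7-dimethyloctane-1,3-diol | OC[C@H]([C@](O)(C)CC[C@H](Cl)C(C)(C)Cl)CCC1OCCO1
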